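The seven-membered ring is traced to a cyclohexane fused to a cyclopropane. Daucane numbering is used: C1 is the methyl-bearing ring-fusion carbon, C4 the isopropyl carbinol, C5 the ring-fusion CH, C6 the ester carbon, C8 and C9 the diol. In the seven-membered ring (C1, C10, C9, C8, C7, C6, C5) the C6 oxygen is homoallylic to a C8=C9 alkene, the precursor of the diol. Everything rests on a cyclopropylcarbinyl-to-homoallyl ring enlargement. Cyclopropyl carbinol 15, a cyclohexane (C1, C10, C9, C8, C6, C5) bridged by C7 across C6–C8, ionises at C9, the C6–C8 bond breaks and 4-(benzyloxy)benzoic acid enters at C6 from the rear. One operation gives the cycloheptene, the C8=C9 alkene and the C6 ester with its configuration.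

Key step: step 9

Remarks: β is the face of the C1 methyl group; C7 is the carbon brought in as a methylene group in step 6. Compounds 7–12 are carried as both epimers at C10 and 15 as both epimers at C9, because these centres become trigonal in steps 7 and 9. Assumptions: chloroprene (1) is bought as its stabilised solution, and in step 2 the antipode of the catalyst is taken that delivers the S aldehyde.

Step 1
Reactants: 1 2-chlorobuta-1,3-diene (chloroprene); 2 isopropylmagnesium chloride
Product: 3 2-(propan-2-yl)buta-1,3-diene
Conditions: NiCl2(Ph2PCH2CH2CH2PPh2) (1 mol %), Et2O, 0 °C → rt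
Reagents that add atoms: none
Why: Kumada cross-coupling of the alkenyl chloride with the secondary Grignard reagent under nickel–bisphosphine catalysis should give the 2-alkyl diene without isomerisation of the isopropyl group; no stereocentre is formed.

Step 2
Reactants: 3 2-(propan-2-yl)buta-1,3-diene; 4 methacrolein
Product: 5 (S)-1-methyl-4-(propan-2-yl)cyclohex-3-ene-1-carbaldehyde
Conditions: oxazaborolidinium triflimide made from α,α-diphenylprolinol, tri(2-methylphenyl)boroxine and HNTf2 (10 mol %), CH2Cl2, −78 → −40 °C
Reagents that add atoms: none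
Why: Lewis-acid-catalysed asymmetric Diels–Alder reaction in which the 2-alkyl diene should add "para" to the formyl-bearing carbon, while the chiral oxazaborolidinium ion bound to the s-trans enal leaves one enantioface open and so sets the quaternary centre C1.

Step 3
Reactants: 5 (S)-1-methyl-4-(propan-2-yl)cyclohex-3-ene-1-carbaldehyde; 6 prop-1-ynylmagnesium bromide
Product: 8 1-[(S)-1-methyl-4-(propan-2-yl)cyclohex-3-en-1-yl]but-2-yn-1-yl acetate (C10 epimers), via bromomagnesium alkoxide 7 (not isolated)
Conditions: 6 (1.3 equiv), THF, −78 → 0 °C; then Ac2O, DMAP (cat.), 0 °C → rt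
Reagents that add atoms: acetic anhydride CC(=O)OC(C)=O
Why: 1,2-addition of the alkynyl Grignard reagent to the aldehyde followed by O-acetylation of the alkoxide in the same flask; the carbinol centre C10 forms unselectively, which is harmless because C10 becomes trigonal in step 7.

Step 4
Reactants: 8 propargylic acetate
Product: 10 (5S)-5,9-dimethyl-8-oxo-5-(2-oxoethyl)dec-2-yn-4-yl acetate (keto-aldehyde; C10 epimers), via secondary ozonide 9 (not isolated)
Conditions: O3, CH2Cl2, −78 °C (Sudan red 7B as indicator); then Me2S, −78 °C → rt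
Reagents that add atoms: ozone [O-][O+]=O
Why: ozonolysis with reductive work-up, in which the electron-rich trisubstituted ring alkene should react far faster than the internal alkyne, so that cleavage of C4=C6 unveils the isopropyl ketone (C4) and the aldehyde (C6) while C1 is untouched.

Step 5
Reactants: 10 keto-aldehyde
Product: 11 1-[(1S,2R,3R)-2-formyl-3-hydroxy-1-methyl-3-(propan-2-yl)cyclopentyl]but-2-yn-1-yl acetate (C1 methyl, C5 formyl and C4 hydroxyl all cis; C10 epimers)
Conditions: pyrrolidine (20 mol %), AcOH (20 mol %), CH2Cl2, 0 °C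
Reagents that add atoms: none
Why: amine-catalysed intramolecular aldol addition (5-enolexo) in which the aldehyde enamine, formed far faster than that of the hindered ketone, attacks the C4 ketone; C5 should place the formyl group trans to the bulky C10 substituent and C4 the isopropyl group trans to the formyl group with the hydroxyl cis and hydrogen-bonded, an arrangement favoured both in the transition state and at equilibrium since C5 epimerises through the enamine.

Step 6
Reactants: 11 β-hydroxy aldehyde
Product: 12 1-[(1S,2R,3R)-2-ethenyl-3-hydroxy-1-methyl-3-(propan-2-yl)cyclopentyl]but-2-yn-1-yl acetate (C10 epimers)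
Conditions: Ph3PCH3Br, KN(SiMe3)2 (2.5 equiv each), THF, −78 → 0 °C
Reagents that add atoms: methylenetriphenylphosphorane C=P(c1ccccc1)(c1ccccc1)c1ccccc1 (made in the flask from methyltriphenylphosphonium bromide)
Why: Wittig methylenation of the aldehyde, in which the tertiary alkoxide takes the first equivalent of ylide, any retro-aldol opening is reversible and recloses to the same favoured diastereomer, and no stereocentre is created.

Step 7
Reactants: 12 enyne acetate
Product: 13 tricyclic enol acetate (trans-fused hydrindene with C1 methyl β and C5–H α; 4β-hydroxy-4α-isopropyl; C9(OAc)=C10; α-cyclopropane C6–C7–C8 with the C8 methyl β)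
Conditions: PtCl2 (5 mol %), toluene, 80 °C
Reagents that add atoms: none
Why: platinum-catalysed cycloisomerisation of a 1,6-enyne propargylic acetate (Ohloff–Rautenstrauch type), in which 1,2-acetoxy migration from C10 to C9 gives a vinyl platinum carbene at C8 that cyclopropanates the C6=C7 vinyl group and thereby closes the six-membered ring; the vinyl group should react in its preferred rotamer (C7 eclipsing C5–H) and a β-cyclopropane would clash with the axial C1 methyl group, so C7 should end on the α face, which fixes C6 and C8.

Step 8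
Reactants: 13 tricyclic enol acetate
Product: 15 cyclopropyl carbinol (9-hydroxy analogue of 14; C9 epimers), via cyclopropyl ketone 14 (not isolated)
Conditions: K2CO3 (cat.), MeOH, 0 °C → rt; then NaBH4, 0 °C
Reagents that add atoms: none
Why: base-catalysed methanolysis of the enol acetate should give the cyclopropyl ketone, which NaBH4 reduces in the same flask; the configuration at C9 does not matter because C9 is ionised in step 9.

Step 9
Reactants: 15 cyclopropyl carbinol; 16 4-(benzyloxy)benzoic acid
Product: 18 (3R,3aS,4S,8aR)-3-hydroxy-6,8a-dimethyl-3-(propan-2-yl)-1,2,3,3a,4,5,8,8a-octahydroazulen-4-yl 4-(benzyloxy)benzoate (O-benzylferutinin), via cyclopropylcarbinyl cation 17 (not isolated)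
Conditions: 16 (4 equiv), Sc(O3SCF3)3 (5 mol %), 4 Å molecular sieves, CH2Cl2/MeNO2, 0 °C → rt
Reagents that add atoms: none
Why: The Lewis acid ionises the cyclopropyl carbinol at C9 to the cyclopropylcarbinyl (bicyclobutonium) cation 17; the internal C6–C8 bond, not the C7–C8 bond (which would leave a primary cation), opens toward the homoallyl cation while carboxylic acid 16 attacks C6 from the rear. The closest known reaction type is the solvolytic cyclopropylcarbinyl-to-homoallyl rearrangement of bicyclo[4.1.0]hept-2-yl systems to cyclohept-3-enyl esters and alcohols, together with the i-steroid rearrangement, which delivers 3β-esters with carboxylic acids. No ring is closed by cyclisation: the seven-membered ring arises by scission of the bond shared by the cyclopropane and the cyclohexane, which takes C7 into the ring (six to seven). The only new stereocentre, C6, is controlled by the cyclopropane, since attack anti to the breaking C6–C8 bond inverts C6 and the α-cyclopropane therefore gives the 6α-ester. The step needs capture at C6 instead of C9 (cyclopropylcarbinyl ester) or C8 (cyclobutyl ester), and ionisation of the cyclopropyl carbinol in preference to the tertiary C4 alcohol; the first should be secured because the strained esters re-ionise under the Lewis acid and drain into the strain-free homoallylic ester, the second by the far higher ionisation rate of a cyclopropyl carbinol and by the trans ring fusion, which keeps the C4 hydroxyl from reaching C7 or C8.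

Step 10
Reactants: 18 O-benzylferutinin
Product: 19 (3R,3aS,4S,6R,7S,8aR)-3,6,7-trihydroxy-6,8a-dimethyl-3-(propan-2-yl)decahydroazulen-4-yl 4-(benzyloxy)benzoate
Conditions: OsO4 (2 mol %), N-methylmorpholine N-oxide (1.5 equiv), acetone/H2O, 0 °C → rt
Reagents that add atoms: N-methylmorpholine N-oxide C[N+]1([O-])CCOCC1; water O
Why: Upjohn syn-dihydroxylation of the trisubstituted C8=C9 alkene, in which OsO4 should approach the α face, away from the axial C1 methyl group that shields the β face (the C6 ester is equatorial), so that C8 and C9 are set together.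

Step 11
Reactants: 19 benzyl-protected triol ester
Product: 20 (3R,3aS,4S,6R,7S,8aR)-3,6,7-trihydroxy-6,8a-dimethyl-3-(propan-2-yl)decahydroazulen-4-yl 4-hydroxybenzoate (CNP0197754.3)
Conditions: H2 (1 atm), Pd on carbon (10 wt %), EtOAc, rt
Reagents that add atoms: none
Why: hydrogenolysis of the benzyl aryl ether over palladium should free the phenol while the alkyl benzoate, the three alcohols and all stereocentres stay untouched, no alkene being left to reduce.

Compound list
1 | 2-chlorobuta-1,3-diene (chloroprene) | C=CC(Cl)=C | starting material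
2 | isopropylmagnesium chloride | CC(C)[Mg]Cl | starting material
3 | 2-(propan-2-yl)buta-1,3-diene | C=CC(=C)C(C)C | intermediate
4 | methacrolein (2-methylprop-2-enal) | CC(=C)C=O | starting material
5 | (S)-1-methyl-4-(propan-2-yl)cyclohex-3-ene-1-carbaldehyde | O=C[C@@]1(C)CCC(C(C)C)=CC1 | intermediate
6 | prop-1-ynylmagnesium bromide | CC#C[Mg]Br | starting material
7 | bromomagnesium 1-[(S)-1-methyl-4-(propan-2-yl)cyclohex-3-en-1-yl]but-2-yn-1-olate (C10 epimers) | CC#CC(O[Mg]Br)[C@@]1(C)CCC(C(C)C)=CC1 | intermediate
8 | 1-[(S)-1-methyl-4-(propan-2-yl)cyclohex-3-en-1-yl]but-2-yn-1-yl acetate (C10 epimers) | CC#CC(OC(C)=O)[C@@]1(C)CCC(C(C)C)=CC1 | intermediate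
9 | secondary ozonide of 8 (1,2,4-trioxolane across C4 and C6) | CC#CC(OC(C)=O)[C@@]1(C)CCC2(C(C)C)OOC(C1)O2 | intermediate
10 | (5S)-5,9-dimethyl-8-oxo-5-(2-oxoethyl)dec-2-yn-4-yl acetate (C10 epimers) | CC#CC(OC(C)=O)[C@](C)(CC=O)CCC(=O)C(C)C | intermediate
11 | 1-[(1S,2R,3R)-2-formyl-3-hydroxy-1-methyl-3-(propan-2-yl)cyclopentyl]but-2-yn-1-yl acetate (C10 epimers) | CC(C)[C@]1(O)CC[C@](C)(C(OC(C)=O)C#CC)[C@H]1C=O | intermediate
12 | 1-[(1S,2R,3R)-2-ethenyl-3-hydroxy-1-methyl-3-(propan-2-yl)cyclopentyl]but-2-yn-1-yl acetate (C10 epimers) | CC(C)[C@]1(O)CC[C@](C)(C(OC(C)=O)C#CC)[C@H]1C=C | intermediate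
13 | tricyclic enol acetate: trans-fused hydrindene (C1 methyl β, C5–H α), 4β-hydroxy-4α-isopropyl, C9(OAc)=C10, α-cyclopropane C6–C7–C8 with C8 methyl β | CC(C)[C@]1(O)CC[C@]2(C)C=C(OC(C)=O)[C@]3(C)C[C@@H]3[C@H]21 | intermediate
14 | cyclopropyl ketone: the C9 ketone (C10 = CH2) corresponding to 13 | CC(C)[C@]1(O)CC[C@]2(C)CC(=O)[C@]3(C)C[C@@H]3[C@H]21 | intermediate
15 | cyclopropyl carbinol: the C9 alcohol of 14 (C9 epimers) | CC(C)[C@]1(O)CC[C@]2(C)CC(O)[C@]3(C)C[C@@H]3[C@H]21 | intermediate
16 | 4-(benzyloxy)benzoic acid | O=C(O)c1ccc(OCc2ccccc2)cc1 | starting material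
17 | cyclopropylcarbinyl cation at C9 derived from 15 | CC(C)[C@]1(O)CC[C@]2(C)C[CH+][C@]3(C)C[C@@H]3[C@H]21 | intermediate
18 | (3R,3aS,4S,8aR)-3-hydroxy-6,8a-dimethyl-3-(propan-2-yl)-1,2,3,3a,4,5,8,8a-octahydroazulen-4-yl 4-(benzyloxy)benzoate | CC(C)[C@]1(O)CC[C@]2(C)CC=C(C)C[C@H](OC(=O)c3ccc(OCc4ccccc4)cc3)[C@H]21 | intermediate
19 | (3R,3aS,4S,6R,7S,8aR)-3,6,7-trihydroxy-6,8a-dimethyl-3-(propan-2-yl)decahydroazulen-4-yl 4-(benzyloxy)benzoate | CC(C)[C@]1(O)CC[C@]2(C)C[C@H](O)[C@](C)(O)C[C@H](OC(=O)c3ccc(OCc4ccccc4)cc3)[C@H]21 | intermediate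
20 | (3R,3aS,4S,6R,7S,8aR)-3,6,7-trihydroxy-6,8a-dimethyl-3-(propan-2-yl)decahydroazulen-4-yl 4-hydroxybenzoate | CC(C)[C@]1(O)CC[C@]2(C)C[C@H](O)[C@](C)(O)C[C@H](OC(=O)c3ccc(O)cc3)[C@H]21 | target

Total step count: 11. Longest linear sequence: 11 steps (1 → 20); acid 16 enters in step 9.

Steps most likely to fail

Step 9 (key step). The cation may be captured at C9 or C8 instead of C6, lose a proton to dienes, or be intercepted by the water that is set free; the tertiary C4 carbinol may also ionise under the Lewis acid. The fallback sets out from 15 and separates the ring enlargement from the ester formation. Dilute HClO4 in aqueous 1,4-dioxane at room temperature (thermodynamic control, water as the nucleophile) should convert 15 into jaeschkeanadiol F1. The secondary C6 hydroxyl of F1 is then acylated with 4-(benzyloxy)benzoyl chloride (DMAP, pyridine, CH2Cl2), the tertiary C4 hydroxyl being inert. This gives 18, where the route is rejoined.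

Step 7. With the methyl-capped alkyne the acetate may undergo the competing 1,3-shift to an allenyl acetate, or the carbene may add to the vinyl group with poor facial control. The fallback sets out from 12 and builds the same ketone through a diazo ketone. Ph3PAuNTf2 in wet 1,4-dioxane should hydrate the alkyne with acetate participation to the α-acetoxy ketone F2. SmI2 (THF/MeOH, −78 °C) removes the acetoxy group to give the ethyl ketone F3. LiN(SiMe3)2 and CF3CO2CH2CF3 give the trifluoroacetyl diketone F4, and methanesulfonyl azide with Et3N turns it into the α-diazo ketone F5. Copper bis(acetylacetonate) in warm toluene then effects intramolecular cyclopropanation of the vinyl group, on the α face for the reasons given in step 7, and returns to 14, which is reduced as in step 8.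

Step 5. The tertiary aldol may dehydrate to the conjugated enal, or the ring may close with the hydroxyl trans to the formyl group. The fallback sets out from 10 and sets C4 by an epoxidation instead. Piperidinium acetate in warm toluene drives the aldol condensation to the enal F6. Weitz–Scheffer epoxidation (t-BuOOH, DBU, CH2Cl2) on the face away from the bulky C10 substituent gives the epoxy aldehyde F7. SmI2 (THF/MeOH, −90 °C) cleaves its C5–O bond, and protonation of the enolate returns to 11.

Further compounds
F1 | step 9 | (3R,3aS,4S,8aR)-6,8a-dimethyl-3-(propan-2-yl)-1,2,3,3a,4,5,8,8a-octahydroazulene-3,4-diol (jaeschkeanadiol) | CC(C)[C@]1(O)CC[C@]2(C)CC=C(C)C[C@H](O)[C@H]21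
F2 | step 7 | α-acetoxy ketone: 1-[(1S,2R,3R)-2-ethenyl-3-hydroxy-1-methyl-3-(propan-2-yl)cyclopentyl]-2-oxobutyl acetate (C10 epimers) | CC(C)[C@]1(O)CC[C@](C)(C(OC(C)=O)C(=O)CC)[C@H]1C=C
F3 | step 7 | ethyl ketone: 1-[(1R,2R,3R)-2-ethenyl-3-hydroxy-1-methyl-3-(propan-2-yl)cyclopentyl]butan-2-one | CC(C)[C@]1(O)CC[C@](C)(CC(=O)CC)[C@H]1C=C
F4 | step 7 | trifluoroacetyl diketone: 3-(trifluoroacetyl) derivative of F3 at C8 | CC(C)[C@]1(O)CC[C@](C)(CC(=O)C(C)C(=O)C(F)(F)F)[C@H]1C=C
F5 | step 7 | α-diazo ketone: 3-diazo-1-[(1R,2R,3R)-2-ethenyl-3-hydroxy-1-methyl-3-(propan-2-yl)cyclopentyl]butan-2-one | CC(C)[C@]1(O)CC[C@](C)(CC(=O)C(C)=[N+]=[N-])[C@H]1C=C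
F6 | step 5 | enal: 1-[(S)-2-formyl-1-methyl-3-(propan-2-yl)cyclopent-2-en-1-yl]but-2-yn-1-yl acetate (C10 epimers) | CC(C)C1=C(C=O)[C@@](C)(C(OC(C)=O)C#CC)CC1
F7 | step 5 | epoxy aldehyde: 4β,5β-epoxide of F6 (oxirane cis to the C1 methyl group) | CC(C)[C@]12CC[C@](C)(C(OC(C)=O)C#CC)[C@@]1(C=O)O2
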